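**Retrosynthetic overview**
- The strategy rests on ring C: C2 carries ring B and lies β to the C4 ketone, and C3 carries the hydroxyl α to it. Cutting the C2–C1' bond and the C3–O bond leaves a planar, achiral 5,7-dioxy-6,8-diprenylchromone whose ring A is a fully substituted, mirror-symmetric phloroglucinol, so no regiochemical choice arises.
- Disconnections: C3–OH (enol silane oxidation anti to the aryl group) ⇒ (2S)-flavanone; C2–C1' (catalytic asymmetric conjugate arylation with an arylboronic acid) ⇒ chromone; O1–C2 and C2–C3 (enaminone, then cyclisation) ⇒ diprenyl acetophenone; two aryl–prenyl bonds ⇒ phloroacetophenone.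
- Ring order: ring A is bought and prenylated first; ring C is closed flat as a 4-pyranone (O1–C2); ring B is attached at C2 in the key step, which closes no ring; C3 is oxygenated last, then the MOM ethers are removed.

Key step: step 5

Assumption: the sense of aryl delivery by the (S)-configured biaryl bisphosphine–rhodium catalyst is assigned by analogy with its behaviour toward 2-cyclohexenone; if a trial run shows the opposite sense, the (R)-ligand is used with no other change. "Prenyl" means 3-methylbut-2-enyl throughout.

**Route**

Step 1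
Reactants: 1 2,4,6-trihydroxyacetophenone; 2 prenyl bromide
Product: 3 2,4,6-trihydroxy-3,5-diprenylacetophenone
Conditions: 2 (2.2 equiv), 10% aq. KOH, 0 °C → rt
Reagents that add atoms: none
Why: Phenoxide C-alkylation of the phloroglucinol ring (in water the solvated ambident anion reacts at carbon), and because the two free ring positions are equivalent and the only ones available, twofold prenylation can give only this constitution, with O-prenyl ethers and over-alkylated dienones removed by chromatography.

Step 2
Reactants: 3 2,4,6-trihydroxy-3,5-diprenylacetophenone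
Product: 4 2-hydroxy-4,6-bis(methoxymethoxy)-3,5-diprenylacetophenone
Conditions: MOMCl (2.3 equiv), i-Pr2NEt (3 equiv), CH2Cl2, 0 °C → rt
Reagents that add atoms: chloromethyl methyl ether, COCCl
Why: Williamson-type acetalisation that should stop at the bis-ether because the last ortho-hydroxyl is locked in a hydrogen bond to the acetyl carbonyl, and since both ortho-hydroxyls are equivalent by symmetry only one bis-ether can form.

Step 3
Reactants: 4 2-hydroxy-4,6-bis(methoxymethoxy)-3,5-diprenylacetophenone
Product: 5 (E)-3-(dimethylamino)-1-[2-hydroxy-4,6-bis(methoxymethoxy)-3,5-diprenylphenyl]prop-2-en-1-one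
Conditions: DMF dimethyl acetal (3 equiv), toluene, 90 °C
Reagents that add atoms: N,N-dimethylformamide dimethyl acetal, COC(OC)N(C)C
Why: Enaminone condensation of the acetyl methyl group with the amide acetal brings in the future C2 as a vinylogous amide with loss of two methanol, under neutral thermal conditions that leave MOM ethers and prenyl groups untouched.

Step 4
Reactants: 5 (E)-3-(dimethylamino)-1-[2-hydroxy-4,6-bis(methoxymethoxy)-3,5-diprenylphenyl]prop-2-en-1-one
Product: 7 5,7-bis(methoxymethoxy)-6,8-diprenylchromone, via 2-(dimethylamino)chromanone aminal 6 (not isolated)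
Conditions: AcOH (10 equiv), toluene, 60 °C
Reagents that add atoms: none
Why: Acid-promoted 6-endo oxa-Michael addition of the free phenol to the protonated enaminone gives the cyclic aminal, and elimination of dimethylamine then leaves the O1–C2 bond of the flat 4-pyranone ring, acetic acid being too weak to cleave aryl MOM ethers or cyclise the prenyl groups.

Step 5
Reactants: 7 5,7-bis(methoxymethoxy)-6,8-diprenylchromone; 8 4-(methoxymethoxy)phenylboronic acid
Product: 9 (2S)-5,7-bis(methoxymethoxy)-2-[4-(methoxymethoxy)phenyl]-6,8-diprenylchroman-4-one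
Conditions: 8 (3 equiv), [Rh(OH)(cod)]2 (2.5 mol%), (S)-MeO-F12-BIPHEP [(S)-2,2'-bis{bis(3,4,5-trifluorophenyl)phosphino}-6,6'-dimethoxy-1,1'-biphenyl] (5.5 mol%), CH2Cl2/H2O (10:1), 25 °C
Reagents that add atoms: none
Why: Transmetalation of 8 to the rhodium hydroxide (monovalent rhodium) gives an aryl–rhodium species that inserts the chromone C2=C3 bond with aryl delivery to C2, and the resulting oxa-π-allyl rhodium enolate is protonated at C3 by water, releasing 9 and regenerating Rh–OH. The closest known reaction type is the Hayashi–Miyaura asymmetric 1,4-addition of arylboronic acids to cyclic enones, which is established for chromones as a route to 2-arylchromanones. No ring is closed: the C2–C1' bond joins ring B to the already closed pyranone, which is thereby dearomatised into the saturated ring C. The only new stereocentre, C2, is set by the chiral bisphosphine on rhodium, which selects the enantioface of the planar, s-trans-locked enone (the substrate has no stereocentre), the (S)-ligand being expected to give 2S. The step needs 1,4- over 1,2-addition, single addition and enantioface control, and these are secured by the unsubstituted C2, the fully substituted ring A, the inertness of the trisubstituted prenyl olefins to aryl–rhodium insertion, and the electron-poor ligand that speeds insertion into the electron-rich chromone at room temperature. The near-neutral biphasic medium avoids the base-induced retro-oxa-Michael opening that would racemise 9.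

Step 6
Reactants: 9 (2S)-5,7-bis(methoxymethoxy)-2-[4-(methoxymethoxy)phenyl]-6,8-diprenylchroman-4-one
Product: 10 (2S)-5,7-bis(methoxymethoxy)-2-[4-(methoxymethoxy)phenyl]-6,8-diprenyl-4-(trimethylsilyloxy)-2H-chromene
Conditions: TMSOTf (1.3 equiv), Et3N (3 equiv), CH2Cl2, −78 → 0 °C; cold aq. NaHCO3 work-up, used crude, light excluded
Reagents that add atoms: trimethylsilyl trifluoromethanesulfonate, C[Si](C)(C)OS(=O)(=O)C(F)(F)F
Why: Soft enolisation (the silyl triflate activates the C4 carbonyl and the amine removes a C3 proton) gives the cyclic enol silane without a free enolate, so the E1cB ring opening that would racemise C2 is avoided, and excess amine at low temperature keeps the silyl triflate from attacking the MOM acetals.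

Step 7
Reactants: 10 (2S)-5,7-bis(methoxymethoxy)-2-[4-(methoxymethoxy)phenyl]-6,8-diprenyl-4-(trimethylsilyloxy)-2H-chromene
Product: 13 (2R,3R)-3-hydroxy-5,7-bis(methoxymethoxy)-2-[4-(methoxymethoxy)phenyl]-6,8-diprenylchroman-4-one, via silyloxy epoxide 11 (not isolated), via 3-O-trimethylsilyl ketone 12 (not isolated)
Conditions: 2-(phenylsulfonyl)-3-phenyloxaziridine (1.2 equiv), CHCl3, 0 → 25 °C; then citric acid, MeOH, rt
Reagents that add atoms: 2-(phenylsulfonyl)-3-phenyloxaziridine, O=S(=O)(c1ccccc1)N1OC1c1ccccc1
Why: Rubottom oxidation in which the electrophilic oxaziridine should transfer oxygen to the electron-rich C3=C4 enol silane bond much faster than to the unactivated prenyl olefins and on the face anti to the C2 aryl group, so that epoxide opening with 1,4-silyl shift places the C3 oxygen trans to ring B (2R,3R, also the more stable diequatorial isomer) before mild acidic methanolysis removes the silyl group.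

Step 8
Reactants: 13 (2R,3R)-3-hydroxy-5,7-bis(methoxymethoxy)-2-[4-(methoxymethoxy)phenyl]-6,8-diprenylchroman-4-one
Product: 14 6,8-diprenylaromadendrin, (2R,3R)-3,5,7-trihydroxy-2-(4-hydroxyphenyl)-6,8-diprenylchroman-4-one
Conditions: 3 M aq. HCl, MeOH, 40 °C, monitored and stopped at full conversion
Reagents that add atoms: none
Why: Acid-catalysed transacetalisation of the three aryl MOM ethers to methanol under dilute, moderately warm conditions of the kind used for prenylated flavonoids, which should neither cyclise the ortho-prenyl phenols to chromans nor disturb the trans C2 and C3 centres.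

**Compound list**
1 | 2,4,6-trihydroxyacetophenone (phloroacetophenone) | CC(=O)c1c(O)cc(O)cc1O | starting material
2 | prenyl bromide (1-bromo-3-methylbut-2-ene) | CC(C)=CCBr | starting material
3 | 2,4,6-trihydroxy-3,5-diprenylacetophenone | CC(=O)c1c(O)c(CC=C(C)C)c(O)c(CC=C(C)C)c1O | intermediate
4 | 2-hydroxy-4,6-bis(methoxymethoxy)-3,5-diprenylacetophenone | CC(=O)c1c(O)c(CC=C(C)C)c(OCOC)c(CC=C(C)C)c1OCOC | intermediate
5 | (E)-3-(dimethylamino)-1-[2-hydroxy-4,6-bis(methoxymethoxy)-3,5-diprenylphenyl]prop-2-en-1-one | CN(C)/C=C/C(=O)c1c(O)c(CC=C(C)C)c(OCOC)c(CC=C(C)C)c1OCOC | intermediate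
6 | 2-(dimethylamino)-5,7-bis(methoxymethoxy)-6,8-diprenylchroman-4-one (racemic aminal, not isolated) | CN(C)C1CC(=O)c2c(OCOC)c(CC=C(C)C)c(OCOC)c(CC=C(C)C)c2O1 | intermediate
7 | 5,7-bis(methoxymethoxy)-6,8-diprenylchromone (4H-chromen-4-one) | O=c1ccoc2c(CC=C(C)C)c(OCOC)c(CC=C(C)C)c(OCOC)c12 | intermediate
8 | 4-(methoxymethoxy)phenylboronic acid | COCOc1ccc(B(O)O)cc1 | starting material
9 | (2S)-5,7-bis(methoxymethoxy)-2-[4-(methoxymethoxy)phenyl]-6,8-diprenylchroman-4-one (tris-MOM flavanone) | CC(C)=CCc1c(OCOC)c(CC=C(C)C)c2c(c1OCOC)C(=O)C[C@@H](c1ccc(OCOC)cc1)O2 | intermediate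
10 | (2S)-5,7-bis(methoxymethoxy)-2-[4-(methoxymethoxy)phenyl]-6,8-diprenyl-4-(trimethylsilyloxy)-2H-chromene | CC(C)=CCc1c(OCOC)c(CC=C(C)C)c2c(c1OCOC)C(O[Si](C)(C)C)=C[C@@H](c1ccc(OCOC)cc1)O2 | intermediate
11 | 3,4-epoxy-4-(trimethylsilyloxy)flavan from 10, epoxide oxygen on the face opposite the C2 aryl group (not isolated) | CC(C)=CCc1c(OCOC)c(CC=C(C)C)c2c(c1OCOC)[C@]3(O[Si](C)(C)C)O[C@@H]3[C@@H](c1ccc(OCOC)cc1)O2 | intermediate
12 | (2R,3R)-5,7-bis(methoxymethoxy)-2-[4-(methoxymethoxy)phenyl]-6,8-diprenyl-3-(trimethylsilyloxy)chroman-4-one (not isolated) | CC(C)=CCc1c(OCOC)c(CC=C(C)C)c2c(c1OCOC)C(=O)[C@H](O[Si](C)(C)C)[C@@H](c1ccc(OCOC)cc1)O2 | intermediate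
13 | (2R,3R)-3-hydroxy-5,7-bis(methoxymethoxy)-2-[4-(methoxymethoxy)phenyl]-6,8-diprenylchroman-4-one (tris-MOM dihydroflavonol) | CC(C)=CCc1c(OCOC)c(CC=C(C)C)c2c(c1OCOC)C(=O)[C@H](O)[C@@H](c1ccc(OCOC)cc1)O2 | intermediate
14 | 6,8-diprenylaromadendrin, (2R,3R)-3,5,7-trihydroxy-2-(4-hydroxyphenyl)-6,8-diprenylchroman-4-one | CC(C)=CCc1c(O)c(CC=C(C)C)c2c(c1O)C(=O)[C@H](O)[C@@H](c1ccc(O)cc1)O2 | target

**Step count**
Total steps: 8. Longest linear sequence: 8 steps (1 → 14); the arylboronic acid 8 is bought.

**Steps most likely to fail**

Step 5. The aryl transfer may stall on this electron-rich chromone while the boronic acid is lost to protodeboronation, or enantioface discrimination may be insufficient. The fallback sets out from 4 and comes back at 9. Claisen–Schmidt condensation of 4 with commercial 4-(methoxymethoxy)benzaldehyde (KOH, EtOH/H2O, rt) should give the 2'-hydroxychalcone F1. Oxa-Michael ring closure (NaOAc, EtOH, reflux) should give the racemic flavanone F2. Kinetic resolution by asymmetric transfer hydrogenation with RuCl(p-cymene)(TsDPEN) in HCO2H/Et3N, using the catalyst antipode that reduces the (2R)-ketone faster, should turn the unwanted enantiomer into the cis-(2R,4R)-flavan-4-ol F3. This leaves (2S)-9, which re-enters at step 6; the prenyl olefins are inert to transfer hydrogenation.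

Step 7. Oxygen transfer may not discriminate cleanly between the enol silane and the two trisubstituted prenyl olefins, and the facial bias from the C2 aryl group may be incomplete. The fallback sets out from 4 and comes back at 14; it sets both stereocentres by a nucleophilic epoxidation that cannot touch unactivated olefins.
- Exhaustive MOM protection of 4 (NaH, MOMCl, DMF, 0 °C) should give the tris-MOM acetophenone F4.
- Claisen–Schmidt condensation with 4-(methoxymethoxy)benzaldehyde (KOH, EtOH) should give the chalcone F5.
- Juliá–Colonna epoxidation (poly-L-leucine, urea–hydrogen peroxide, DBU, THF; polyleucine antipode chosen for this sense) should give the (αR,βS)-epoxy ketone F6.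
- HCl in MeOH then removes the MOM ethers, and the freed ortho-phenol opens the epoxide at the benzylic carbon with inversion (6-endo) while the α-carbinol centre is retained, giving trans-(2R,3R) 14 directly.

Step 1. The ambident phloroglucinol anion may alkylate on oxygen or twice at one carbon to give dearomatised dienones, and mono- or tri-prenylated material may dominate. The fallback sets out from 1 and comes back at 3 with no new intermediate: Friedel–Crafts prenylation of the neutral phenol with 2-methylbut-3-en-2-ol and BF3·OEt2 in dioxane at rt. This is electrophilic substitution by a prenyl cation equivalent, not phenoxide alkylation, and recovered mono-prenyl material can be resubmitted.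

**Further compounds**
F1 | step 5 | (E)-1-[2-hydroxy-4,6-bis(methoxymethoxy)-3,5-diprenylphenyl]-3-[4-(methoxymethoxy)phenyl]prop-2-en-1-one | COCOc1ccc(/C=C/C(=O)c2c(O)c(CC=C(C)C)c(OCOC)c(CC=C(C)C)c2OCOC)cc1
F2 | step 5 | racemic 5,7-bis(methoxymethoxy)-2-[4-(methoxymethoxy)phenyl]-6,8-diprenylchroman-4-one | CC(C)=CCc1c(OCOC)c(CC=C(C)C)c2c(c1OCOC)C(=O)CC(c1ccc(OCOC)cc1)O2
F3 | step 5 | (2R,4R)-5,7-bis(methoxymethoxy)-2-[4-(methoxymethoxy)phenyl]-6,8-diprenylchroman-4-ol (cis) | CC(C)=CCc1c(OCOC)c(CC=C(C)C)c2c(c1OCOC)[C@H](O)C[C@H](c1ccc(OCOC)cc1)O2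
F4 | step 7 | 2,4,6-tris(methoxymethoxy)-3,5-diprenylacetophenone | CC(=O)c1c(OCOC)c(CC=C(C)C)c(OCOC)c(CC=C(C)C)c1OCOC
F5 | step 7 | (E)-3-[4-(methoxymethoxy)phenyl]-1-[2,4,6-tris(methoxymethoxy)-3,5-diprenylphenyl]prop-2-en-1-one | COCOc1ccc(/C=C/C(=O)c2c(OCOC)c(CC=C(C)C)c(OCOC)c(CC=C(C)C)c2OCOC)cc1
F6 | step 7 | (αR,βS)-trans-epoxide of chalcone F5, [(2R,3S)-3-[4-(methoxymethoxy)phenyl]oxiran-2-yl][2,4,6-tris(methoxymethoxy)-3,5-diprenylphenyl]methanone | O=C(c1c(OCOC)c(CC=C(C)C)c(OCOC)c(CC=C(C)C)c1OCOC)[C@@H]1O[C@H]1c1ccc(OCOC)cc1
F0 | step 1 | none | none
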